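I must choose a temperature for this run, so I ask what each setting does to the target. Solid reagent dissolves to give partner. Partner turns starting material into target and second substrate into second product. Starting material also meets second substrate to give cross product and meets target to give side product, while protic impurity quenches second substrate.

| flask | starting material | second substrate | solid reagent | protic impurity | temperature | time |
|---|---|---|---|---|---|---|
| amber | 0.40 M | 0.200 M | 0.400 M | 0.0400 M | 75 °C | 4.0 h |
| teal | 0.40 M | 0.200 M | 0.400 M | 0.0400 M | 100 °C | 4.0 h |
| ochre | 0.40 M | 0.200 M | 0.400 M | 0.0400 M | 50 °C | 4.0 h |

- which flask leads in amount of target, in percent of the starting material charged ("all alike" within 1.5 percentage points) (amber / teal / ochre / all alike)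
- how much target is there at the end, in percent of the starting material charged: amber
- how much target is there at the end, in percent of the starting material charged: teal
- how much target is there at the end, in percent of the starting material charged: ochre

- in percentages every species weighs as the starting material in it: one side product counts as two
- as a solid, counted per litre of solution: solid reagent
- all constants are for 50 °C and move with temperature by the activation energies
- at the start none of the solid reagent is in solution

    starting material + partner → target (k1 = 1.1 × 10⁻⁴ M⁻¹ s⁻¹, Ea1 = 87.0 kJ mol⁻¹)
    second substrate + partner → second product (k2 = 1.1 × 10⁻⁴ M⁻¹ s⁻¹, Ea2 = 75.0 kJ mol⁻¹)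
    starting material + second substrate → cross product (k3 = 6.2 × 10⁻⁵ M⁻¹ s⁻¹, Ea3 = 68.0 kJ mol⁻¹)
    solid reagent ⇌ partner, rate k4*(cs4 - [partner]) while solid is left; crystals form when [partner] > cs4 (cs4 = 0.31 M, k4 = 2.0 × 10⁻⁴ s⁻¹)
    starting material + target → side product (k5 = 4.7 × 10⁻⁵ M⁻¹ s⁻¹, Ea5 = 80.0 kJ mol⁻¹)
    second substrate + protic impurity → quenched substrate (k6 = 0.0052 M⁻¹ s⁻¹, Ea6 = 72.0 kJ mol⁻¹)
    (constants at 50 °C)

Time is the first setting, and I reckon it in ochre, at 50 °C, where the constants are given. As a first answer I let partner stand at its solubility, 0.31 M, for the whole 4.0 h. Starting material then decays pseudo-first-order through 0.491 lifetimes, and 38.8 % of it reacts.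

But partner starts from nothing and is consumed, so I put that back and go round once more. Protic impurity has a lifetime of about 0.267 h against second substrate, so I take its 0.0400 M off second substrate early, which leaves 0.160 M. Partner is therefore used at a first-order rate of 0.222 h⁻¹, and this is slower than the dissolution coefficient, 0.72 h⁻¹. So partner climbs to a plateau of 0.237 M with a time constant of 1.06 h.

Summing that rise over the run gives 0.278. This is the reach, the number of lifetimes of starting material under the target-making step that the partner present up to a given time has supplied. It gives 24.3 % of the starting material turned to target, which is my figure for ochre. Past the rise, the reach in ochre grows at 0.0939 h⁻¹, so more time means more target here.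

Temperature is the second setting. From ochre to teal the target-making step speeds up 77 times, the side-product step 54 times and the cross step 30 times, but the dissolution coefficient carries no activation energy. In teal, starting material at its charge uses partner at 12.1 h⁻¹, far faster than the 0.72 h⁻¹ of dissolution. On that account I do not carry the plateau reckoning into teal, and the cross step takes no partner. I expect a maximum somewhere between, and my reckoning stops short of a number for amber or teal.

The forecast names amber as the leader, with 41 % in amber, 30 % in teal and 21 % in ochre. Its ochre figure lies below mine. It speaks of how “slow, temperature-independent dissolution starves the partner”.

The simulation has amber leading, with 41.5 % in amber, 27.4 % in teal and 21.1 % in ochre, and the best temperature between ochre and teal lies at 73.5 °C.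

In ochre the quench of second substrate by protic impurity has 92 % of its turnover up to the asked time behind it at 0.800 h, while the target-making step has 9.4 %. The target-making step runs on while solid reagent dissolves, and at the end 6.98 % of that reagent is still solid and 65 % of the starting material remains. The reach of 0.278 stands for 24.3 % in ochre, against 21.1 % of target in the flask. The same flask read at 1.5 h has a reach of 0.0654, which stands for 6.33 %, and the flask then holds 5.93 % of target.

Its constants were set for the occasion.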